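All runs are simulated for an exercise, noise included.

A small charge of X, 6.6 mM under Q held at 0.76 mM, gave me the one run I had, and I went through it slowly, in shares of the charge, to see what Monday's, Wednesday's and Friday's flasks would give.

in all of them: Q 0.76 mM (held)
- north-east: X 6.6 mM; run made earlier
- Monday's: X 6.0 mM; time 20 h
- Wednesday's: X 12 mM; time 20 h
- Friday's: X 25 mM; time 20 h

north-east run (percent of the X charged)

| time / h | D / % | X / % |
|---|---|---|
| 1.33 | 3.6 | 0.2 |
| 3.00 | 9.8 | 0.5 |
| 4.00 | 11.0 | 0 |
| 6.00 | 17.6 | 0.3 |
| 8.00 | 25.7 | 0 |

(readings scatter by 1 percentage point)

- what was read earlier has a scatter of 1 percentage point, one standard deviation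
- at the start none of X is in solution
- at the start none of Q is in solution
- a reading or a percentage of D counts all its forms, free or not
- "hardly changes" means that all values lie within two and a half points (for a concentration: within two and a half percent of the largest)

- amount of D at the end, in percent of the X charged for Monday's, Wednesday's, Friday's, in this order
- how that number moves from the first to the last of them (falls, then rises / rises, then falls / rises all the way / falls all the way / hardly changes)

In the first instants the solid moved fastest: by 1.33 h nearly all of the north-east X had left it, with 0.2% still read as X and 3.6% as D, so I took the other 96.2% to be dissolved. Dividing the emptying pace of the solid by the pace of D, so that time dropped out, I read a ratio of at least 23.4, which meant that D was made from a dissolved stock.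

Through the middle D climbed to 25.7% at 8.00 h, and there the readings could not choose between two curves. One was a straight line. The other was a pseudo-first-order curve, in which a fixed share of the dissolved stock reacts each hour. Drawn through that last reading, the curve gave 10.5% at 3.00 h against 9.8% read, a gap smaller than the scatter of 1 percentage point.

For the end I therefore carried both. The share of the north-east charge that the straight line reaches at 20 h I called the reach, 64.2%. If the hourly amount of D is the same in every flask, as it might be with Q held alike, a flask's reach scales inversely with its charge: 70.7% for Monday's, 35.3% for Wednesday's and 17.0% for Friday's. The curve instead gives 52.4% of any charge that dissolves. My own reckoning, which is not the forecast's, put each flask between its reach and that curve, falling from Monday's to Friday's.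

The forecast said 68%, 34% and 16%, falls all the way, on the ground that “I therefore expect the same mM/h in every run while solid remains”, so that its Wednesday's value stood lower than my 35.3% and its Friday's value lower than my 17.0%.

The flasks gave 58.2%, 44.8% and 26.5%, falls all the way.

    X ⇌ L, rate k1*(cs1 - [L]) while solid is left; crystals form when [L] > cs1 (solubility = 16.0 mM, k = 0.0126 /min)
    L + Z → D (k = 2.51 /M/min)
    Z → E (k = 0.00590 /min)
    J ⇌ D, rate k4*(cs4 - [D]) while solid is left; crystals form when [D] > cs4 (solubility = 8.90 mM, k = 0.0200 /min)
    Z + D ⇌ G, settled at all times (K = 584 /M)
    Q ⇌ Z, rate k6*(csat - [Z]) (kL = 0.0115 /min)

Set against its reach, Monday's D came to 0.823 of it, Wednesday's to 1.27 and Friday's to 1.56. At 20.0 h Friday's flask still held 11.3% of its charge as solid X.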